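**Plan**

- Feature: rings A and B share the quaternary C10, and the chain O=C3–C2–C1–C10–C9=C8(O), with further oxygen at C4, is the δ,ε-unsaturated ketone that an oxy-Cope shift leaves behind. This traces the decalin to a 2-vinylbicyclo[2.2.2]oct-5-en-2-ol made from dearomatised 2,6-dimethoxy-4-methylphenol.
- Cuts, in retrosynthetic order: C5–OOH (ene reaction, C4=C15 back to C4=C5); C11–C12 (carbonylation); C4–C15 (cross-coupling); C1–C10 with re-closure of C3–C8 (retro-oxy-Cope); C2–C3 (vinyl addition); C5–C6 and C7–C8 (Diels–Alder).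
- Forward: ring B arises first as the cyclohexene inside the Diels–Alder bicyclooctenone, and ring A closes in the oxy-Cope shift. C15, the C8 and C3 oxygens, C12 and the hydroperoxide follow.
- Stereochemistry: the endo Diels–Alder fixes C7 against the future C5/C10, and resolution of the adduct gives the absolute series. The [3,3] shift relays this to C10. C8 comes from equatorial hydride attack, C3 from axial hydride attack, and C5 from singlet oxygen adding anti to the C10 methyl.

Key step: step 5

Remark: decalin intermediates carry eudesmane numbering (ring A = C1–C5 and C10; ring B = C5–C10; C14 on C10, C15 on C4, C11–C13 on C7) and β is the face of the C10 methyl. The acetyl group is carried as a 1,3-dithiane because a dioxolane would not survive the ketal hydrolysis of step 6 and would expose a C7-acetyl/C8-ketone β-diketone. Which eluting enantiomer is kept in step 2 is to be settled by X-ray analysis of 6.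

**Step 1**
Reactants: 1 2,6-dimethoxy-4-methylphenol; 2 but-3-en-2-one
Product: 4 rac-(1R*,4S*,7S*)-7-acetyl-1,3,3-trimethoxy-5-methylbicyclo[2.2.2]oct-5-en-2-one (acetyl endo), via masked o-benzoquinone 3 (not isolated)
Conditions: PhI(OAc)2 (1.1 equiv), MeOH, 2 (10 equiv), slow addition of 1, 0 °C → rt
Reagents that add atoms: methanol, CO
Why: Oxidative dearomatisation gives the ortho-quinone monoketal, which excess enone traps in a Diels–Alder reaction before it can dimerise; the acetyl-bearing carbon bonds to the methoxy-substituted diene terminus next to the carbonyl (the 2-methoxy and 4-methyl groups direct the same way) and endo addition places the acetyl group syn to the new C5=C6 bridge, which sets C7 relative to C1 and C4.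

**Step 2**
Reactants: 4 racemic adduct
Product: 5 (1R,4S,7S)-7-acetyl-1,3,3-trimethoxy-5-methylbicyclo[2.2.2]oct-5-en-2-one
Conditions: preparative SFC, amylose tris(3,5-dimethylphenylcarbamate) phase, CO2/MeOH
Reagents that add atoms: none
Why: Resolution on a chiral stationary phase at the first chiral, rigid intermediate supplies the absolute configuration of C7 (and thereby of C10) before any further material is invested.

**Step 3**
Reactants: 5 resolved adduct
Product: 6 (1R,4S,7S)-1,3,3-trimethoxy-5-methyl-7-(2-methyl-1,3-dithian-2-yl)bicyclo[2.2.2]oct-5-en-2-one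
Conditions: propane-1,3-dithiol (1.2 equiv), BF3·OEt2 (0.3 equiv), CH2Cl2, −20 → 0 °C
Reagents that add atoms: propane-1,3-dithiol, SCCCS
Why: Thioketalisation should take only the unhindered methyl ketone, since the bridging ketone sits between two fully substituted carbons and the α-keto ketal resists ionisation; the dithiane tolerates Grignard reagent, KH, aqueous acid and hydride.

**Step 4**
Reactants: 6 dithiane ketone; 7 vinylmagnesium bromide
Product: 8 (1R,2R,4S,7S)-1,3,3-trimethoxy-5-methyl-7-(2-methyl-1,3-dithian-2-yl)-2-vinylbicyclo[2.2.2]oct-5-en-2-ol (vinyl syn to C5=C6)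
Conditions: 7 (1.5 equiv), THF, −78 → 0 °C; aq. NH4Cl
Reagents that add atoms: none
Why: Grignard 1,2-addition to the non-enolisable ketone should come from the open face beside the C5=C6 bridge, because the other face is screened by the exo hydrogens of the C7–C8 bridge, which sets C2 with the vinyl group syn to the alkene.

**Step 5**
Reactants: 8 vinyl carbinol
Product: 10 (4aR,7S,8aS)-1,1,6-trimethoxy-4a-methyl-7-(2-methyl-1,3-dithian-2-yl)-3,4,4a,7,8,8a-hexahydronaphthalen-2(1H)-one (cis-decalin; eudesmane numbering: 3-oxo-4,4-dimethoxy-8-methoxy-Δ8 with 5β-H 7β-dithianyl 10β-methyl), via potassium enolate 9 (not isolated)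
Conditions: KH (2 equiv), 18-crown-6 (1.2 equiv), THF, 0 °C → rt; aq. NH4Cl
Reagents that add atoms: none
Why: KH with 18-crown-6 gives the dissociated potassium alkoxide of 8, whose 3-oxido-1,5-diene CH2=CH–C2(O–)–C1–C6=C5 (bicyclic numbering) undergoes a concerted [3,3] sigmatropic shift through the boat transition state that the bicycle enforces: the vinyl terminus bonds to the methyl-bearing alkene carbon (the eudesmane C1–C10 bond) while the strained C1–C2 bond between methoxy bridgehead and carbinol carbon breaks, giving enolate 9 and, on protonation, ketone 10. The closest known reaction type is the anionic oxy-Cope rearrangement of 2-vinylbicyclo[2.2.2]oct-5-en-2-ols obtained from masked o-benzoquinone Diels–Alder adducts, which gives cis-decalins. Ring A (six-membered) is closed by this sigmatropic C–C bond formation as the bicycle opens, with no ionic or radical cyclisation, while ring B is the cyclohexene already present. The single new stereocenter, quaternary C10, is set by suprafacial delivery of the vinyl carbon to the alkene face that looks at the carbinol bridge, so the methyl group ends cis to H-5 and to the endo C7 substituent; C5 and C7 are carried over unchanged. The step needs the [3,3] shift to win over a [1,3] shift or fragmentation, and this is secured by the syn arrangement of vinyl group and alkene fixed in step 4, by relief of bicyclic strain and by the bridgehead methoxy group, which turns the cleaved carbon into a stabilised enol ether.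

**Step 6**
Reactants: 10 cis-decalin ketone
Product: 12 4-hydroxy-10β-methyl-7β-(2-methyl-1,3-dithian-2-yl)-Δ4-octalin-3,8-dione (diosphenol), via 3,8-diketone 4,4-dimethyl ketal 11 (not isolated)
Conditions: 3 M aq. HCl, THF, 50 °C, argon
Reagents that add atoms: water, O
Why: Acid hydrolysis frees the C8 ketone from the enol ether and then the α-keto ketal, and the 3,4-dione should enolise toward C5 to the fully substituted diosphenol (as 4-hydroxy-4-en-3-one steroids do), which removes the C5 stereocenter as intended; C7 stays β because the bulky dithianyl group is equatorial there, so enolisation of the C8 ketone returns to the same isomer.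

**Step 7**
Reactants: 12 diosphenol
Product: 13 10β-methyl-7β-(2-methyl-1,3-dithian-2-yl)-3,8-dioxo-Δ4-octalin-4-yl trifluoromethanesulfonate
Conditions: PhNTf2 (1.2 equiv), Et3N, DMAP (cat.), CH2Cl2, 0 °C → rt
Reagents that add atoms: N-phenylbis(trifluoromethanesulfonimide), O=S(=O)(N(c1ccccc1)S(=O)(=O)C(F)(F)F)C(F)(F)F
Why: Enol triflate formation takes place only at the acidic diosphenol hydroxyl under amine base, which leaves the C3 and C8 ketones untouched.

**Step 8**
Reactants: 13 enol triflate
Product: 14 4,10β-dimethyl-7β-(2-methyl-1,3-dithian-2-yl)-Δ4-octalin-3,8-dione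
Conditions: Me2Zn (2 equiv), Pd(PPh3)4 (5 mol %), THF, 0 → 40 °C
Reagents that add atoms: dimethylzinc, C[Zn]C
Why: Negishi coupling (oxidative addition of zerovalent palladium into the electron-poor alkenyl triflate, methyl transfer from zinc, reductive elimination) installs C15, and dimethylzinc does not add to ketones without activation.

**Step 9**
Reactants: 14 enedione
Product: 15 8β-hydroxy-4,10β-dimethyl-7β-(2-methyl-1,3-dithian-2-yl)-Δ4-octalin-3-one
Conditions: LiBH(sec-Bu)3 (1.1 equiv), THF, −78 °C; aq. NH4Cl (no peroxide work-up)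
Reagents that add atoms: none
Why: The bulky borohydride should reduce the saturated C8 ketone faster than the hindered, fully substituted enone, and equatorial attack from the α side (the axial β approach is blocked by the syn-axial C10 methyl) gives the axial 8β-alcohol, cis to the C7 substituent.

**Step 10**
Reactants: 15 8β-alcohol
Product: 16 8β-acetoxy-4,10β-dimethyl-7β-(2-methyl-1,3-dithian-2-yl)-Δ4-octalin-3-one
Conditions: Ac2O, DMAP, pyridine, rt → 40 °C
Reagents that add atoms: acetic anhydride, CC(=O)OC(C)=O
Why: DMAP-catalysed acylation with the smallest anhydride should still reach the hindered axial alcohol.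

**Step 11**
Reactants: 16 acetoxy enone
Product: 17 8β-acetoxy-4,10β-dimethyl-7β-(2-methyl-1,3-dithian-2-yl)-Δ4-octalin-3β-ol
Conditions: NaBH4, CeCl3·7H2O, MeOH, −78 → −40 °C
Reagents that add atoms: none
Why: Luche 1,2-reduction delivers hydride axially from the α face of the 10β-methyl Δ4-3-ketone and so gives the pseudo-equatorial 3β-alcohol, with the acetate untouched at low temperature.

**Step 12**
Reactants: 17 allylic alcohol
Product: 18 8β-acetoxy-3β-(2-methylpropanoyloxy)-4,10β-dimethyl-7β-(2-methyl-1,3-dithian-2-yl)-Δ4-octalin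
Conditions: (i-PrCO)2O, Et3N, DMAP (cat.), CH2Cl2, 0 °C → rt
Reagents that add atoms: 2-methylpropanoic anhydride, CC(C)C(=O)OC(=O)C(C)C
Why: Standard DMAP-catalysed acylation of the unhindered allylic alcohol with retention at C3.

**Step 13**
Reactants: 18 diester dithiane
Product: 19 7β-acetyl-8β-acetoxy-3β-(2-methylpropanoyloxy)-4,10β-dimethyl-Δ4-octalin
Conditions: MeI (excess), CaCO3, MeCN/H2O (9:1), 45 °C
Reagents that add atoms: water, O
Why: S-alkylative hydrolysis of the dithiane under buffered, non-oxidising conditions frees the methyl ketone without touching the tetrasubstituted alkene or the two esters.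

**Step 14**
Reactants: 19 methyl ketone
Product: 21 1-[8β-acetoxy-3β-(2-methylpropanoyloxy)-4,10β-dimethyl-Δ4-octalin-7β-yl]vinyl trifluoromethanesulfonate, via potassium enolate 20 (not isolated)
Conditions: KN(SiMe3)2 (1.05 equiv), THF, −78 °C, then N-(5-chloropyridin-2-yl)bis(trifluoromethanesulfonimide), −78 °C
Reagents that add atoms: N-(5-chloropyridin-2-yl)bis(trifluoromethanesulfonimide), O=S(=O)(N(c1ccc(Cl)cn1)S(=O)(=O)C(F)(F)F)C(F)(F)F
Why: Kinetic deprotonation by the hindered amide at −78 °C takes the methyl group (not the C7 methine or the less acidic esters), and immediate O-sulfonylation with a triflimide that reacts at this temperature gives the terminal enol triflate before the enolate can equilibrate.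

**Step 15**
Reactants: 21 enol triflate
Product: 22 methyl 8β-acetoxy-3β-(2-methylpropanoyloxy)eudesma-4,11(13)-dien-12-oate
Conditions: Pd(OAc)2 (5 mol %), PPh3 (10 mol %), CO (1 atm), MeOH, Et3N, DMF, rt → 45 °C
Reagents that add atoms: carbon monoxide, [C-]#[O+]; methanol, CO
Why: Palladium-catalysed methoxycarbonylation of the alkenyl triflate (oxidative addition, CO insertion, methanolysis) adds C12 as the acrylate, while the hindered allylic ester on the tetrasubstituted alkene should not ionise competitively.

**Step 16**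
Reactants: 22 dienoate
Product: 23 methyl 8β-acetoxy-5α-hydroperoxy-3β-(2-methylpropanoyloxy)eudesma-4(15),11(13)-dien-12-oate (3S,5S,7R,8R,10R)
Conditions: O2, tetraphenylporphyrin (cat.), visible light, CH2Cl2, −20 °C
Reagents that add atoms: dioxygen, O=O
Why: In the Schenck ene reaction singlet oxygen adds to the electron-rich C4=C5 bond on the α face, anti to the axial C10 methyl, which sets C5; on that face only the C15 hydrogens and H-3 are aligned (H-6α lies in the alkene plane) and H-3 sits on the acyloxy-bearing carbon, so abstraction from C15 should give the 5α-hydroperoxide with the C4=C15 bond, the acrylate being inert.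

**Compound list**

1 | 2,6-dimethoxy-4-methylphenol | Cc1cc(OC)c(O)c(OC)c1 | starting material
2 | but-3-en-2-one | C=CC(C)=O | starting material
3 | 2,6,6-trimethoxy-4-methylcyclohexa-2,4-dien-1-one (masked o-benzoquinone) | COC1=CC(C)=CC(OC)(OC)C1=O | intermediate
4 | rac-(1R*,4S*,7S*)-7-acetyl-1,3,3-trimethoxy-5-methylbicyclo[2.2.2]oct-5-en-2-one | O=C1C(OC)(OC)[C@H]2C[C@H](C(C)=O)[C@]1(OC)C=C2C.O=C1C(OC)(OC)[C@@H]2C[C@@H](C(C)=O)[C@@]1(OC)C=C2C | intermediate
5 | (1R,4S,7S)-7-acetyl-1,3,3-trimethoxy-5-methylbicyclo[2.2.2]oct-5-en-2-one | O=C1C(OC)(OC)[C@H]2C[C@H](C(C)=O)[C@]1(OC)C=C2C | intermediate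
6 | (1R,4S,7S)-1,3,3-trimethoxy-5-methyl-7-(2-methyl-1,3-dithian-2-yl)bicyclo[2.2.2]oct-5-en-2-one | O=C1C(OC)(OC)[C@H]2C[C@H](C3(C)SCCCS3)[C@]1(OC)C=C2C | intermediate
7 | vinylmagnesium bromide | C=C[Mg]Br | starting material
8 | (1R,2R,4S,7S)-1,3,3-trimethoxy-5-methyl-7-(2-methyl-1,3-dithian-2-yl)-2-vinylbicyclo[2.2.2]oct-5-en-2-ol | C=C[C@]1(O)C(OC)(OC)[C@H]2C[C@H](C3(C)SCCCS3)[C@]1(OC)C=C2C | intermediate
9 | potassium C2=C3 enolate of 10 | CC1(SCCCS1)[C@H]2C[C@@H]3C(OC)(OC)C([O-])=CC[C@]3(C)C=C2OC.[K+] | intermediate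
10 | (4aR,7S,8aS)-1,1,6-trimethoxy-4a-methyl-7-(2-methyl-1,3-dithian-2-yl)-3,4,4a,7,8,8a-hexahydronaphthalen-2(1H)-one | CC1(SCCCS1)[C@H]2C[C@@H]3C(OC)(OC)C(=O)CC[C@]3(C)C=C2OC | intermediate
11 | 4,4-dimethoxy-10β-methyl-7β-(2-methyl-1,3-dithian-2-yl)-5βH-decalin-3,8-dione | CC1(SCCCS1)[C@H]2C[C@@H]3C(OC)(OC)C(=O)CC[C@]3(C)CC2=O | intermediate
12 | 4-hydroxy-10β-methyl-7β-(2-methyl-1,3-dithian-2-yl)-Δ4-octalin-3,8-dione | CC1(SCCCS1)[C@H]2CC3=C(O)C(=O)CC[C@]3(C)CC2=O | intermediate
13 | 10β-methyl-7β-(2-methyl-1,3-dithian-2-yl)-3,8-dioxo-Δ4-octalin-4-yl trifluoromethanesulfonate | CC1(SCCCS1)[C@H]2CC3=C(OS(=O)(=O)C(F)(F)F)C(=O)CC[C@]3(C)CC2=O | intermediate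
14 | 4,10β-dimethyl-7β-(2-methyl-1,3-dithian-2-yl)-Δ4-octalin-3,8-dione | CC1(SCCCS1)[C@H]2CC3=C(C)C(=O)CC[C@]3(C)CC2=O | intermediate
15 | 8β-hydroxy-4,10β-dimethyl-7β-(2-methyl-1,3-dithian-2-yl)-Δ4-octalin-3-one | CC1(SCCCS1)[C@H]2CC3=C(C)C(=O)CC[C@]3(C)C[C@H]2O | intermediate
16 | 8β-acetoxy-4,10β-dimethyl-7β-(2-methyl-1,3-dithian-2-yl)-Δ4-octalin-3-one | CC1(SCCCS1)[C@H]2CC3=C(C)C(=O)CC[C@]3(C)C[C@H]2OC(C)=O | intermediate
17 | 8β-acetoxy-4,10β-dimethyl-7β-(2-methyl-1,3-dithian-2-yl)-Δ4-octalin-3β-ol | CC1(SCCCS1)[C@H]2CC3=C(C)[C@@H](O)CC[C@]3(C)C[C@H]2OC(C)=O | intermediate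
18 | 8β-acetoxy-3β-(2-methylpropanoyloxy)-4,10β-dimethyl-7β-(2-methyl-1,3-dithian-2-yl)-Δ4-octalin | CC1(SCCCS1)[C@H]2CC3=C(C)[C@@H](OC(=O)C(C)C)CC[C@]3(C)C[C@H]2OC(C)=O | intermediate
19 | 7β-acetyl-8β-acetoxy-3β-(2-methylpropanoyloxy)-4,10β-dimethyl-Δ4-octalin | CC(=O)[C@H]1CC2=C(C)[C@@H](OC(=O)C(C)C)CC[C@]2(C)C[C@H]1OC(C)=O | intermediate
20 | potassium C11=C13 enolate of 19 | C=C([O-])[C@H]1CC2=C(C)[C@@H](OC(=O)C(C)C)CC[C@]2(C)C[C@H]1OC(C)=O.[K+] | intermediate
21 | 1-[8β-acetoxy-3β-(2-methylpropanoyloxy)-4,10β-dimethyl-Δ4-octalin-7β-yl]vinyl trifluoromethanesulfonate | C=C(OS(=O)(=O)C(F)(F)F)[C@H]1CC2=C(C)[C@@H](OC(=O)C(C)C)CC[C@]2(C)C[C@H]1OC(C)=O | intermediate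
22 | methyl 8β-acetoxy-3β-(2-methylpropanoyloxy)eudesma-4,11(13)-dien-12-oate | C=C(C(=O)OC)[C@H]1CC2=C(C)[C@@H](OC(=O)C(C)C)CC[C@]2(C)C[C@H]1OC(C)=O | intermediate
23 | methyl 8β-acetoxy-5α-hydroperoxy-3β-(2-methylpropanoyloxy)eudesma-4(15),11(13)-dien-12-oate | C=C(C(=O)OC)[C@H]1C[C@@]2(OO)C(=C)[C@@H](OC(=O)C(C)C)CC[C@]2(C)C[C@H]1OC(C)=O | target

**Step count**

Total steps: 16. Longest linear sequence: 16 steps, from 1.

**Steps most likely to fail**

Step 14. The potassium enolate may transfer the neighbouring acetyl group to itself (intramolecular Claisen-type acyl migration), or it may equilibrate to the C7 enolate and expel acetate by β-elimination. The fallback avoids any enolate. It sets out from 19, which is condensed with 1,2-bis(tert-butyldimethylsilyl)hydrazine under catalytic Sc(OTf)3 to the N-silyl hydrazone F1. Iodine and 1,1,3,3-tetramethylguanidine (Barton vinyl iodide synthesis) should then give the terminal 2-iodoalkene F2, because the C7 methine is hindered. F2 is carbonylated under the conditions of step 15 and the route is rejoined at 22.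

Step 16. Hydrogen abstraction at C3 (toward an enol ester) or attack of singlet oxygen on the β face may erode regio- and facial selectivity, and the allylic hydroperoxide may degrade during irradiation. The fallback builds the C5–O bond by an ionic sequence from 22. Hydroxyselenation with N-(phenylseleno)phthalimide, water and catalytic camphorsulfonic acid should place selenium on the α face at C4 and hydroxyl at C5, the carbon further from the acyloxy group, giving the 4α-phenylselanyl-5β-alcohol F3. Oxidation with H2O2/pyridine and syn elimination of the selenoxide can only run toward C15 (C5 has no hydrogen and elimination toward the oxygen-bearing C3 is disfavoured), giving the 5β-hydroxy-4(15)-ene F4. Perhydrolysis of this tertiary allylic alcohol with concentrated H2O2 in Et2O and catalytic H2SO4 at 0 °C goes through the allyl cation, which should be captured at C5 from the α face, and the route is rejoined at 23.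

Step 6. Hydrolysis of the α-keto ketal may be slow or incomplete, with decomposition on forcing. The fallback removes the deactivating carbonyl first. It sets out from 10, whose C3 ketone is reduced with NaBH4 to the 3-hydroxy ketal F5 (C3 epimers, of no consequence). Mild aqueous acid (oxalic acid, THF/H2O) then cleaves the enol ether and the now ordinary ketal to the 3-hydroxy-4,8-dione F6. Parikh–Doering oxidation (SO3·pyridine, DMSO, i-Pr2NEt) gives the 3,4-dione, which enolises, and the route is rejoined at 12.

**Further compounds**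

F1 | step 14 | N-(tert-butyldimethylsilyl)hydrazone of 19 | CC(=NN[Si](C)(C)C(C)(C)C)[C@H]1CC2=C(C)[C@@H](OC(=O)C(C)C)CC[C@]2(C)C[C@H]1OC(C)=O
F2 | step 14 | 7β-(1-iodovinyl)-8β-acetoxy-3β-(2-methylpropanoyloxy)-4,10β-dimethyl-Δ4-octalin | C=C(I)[C@H]1CC2=C(C)[C@@H](OC(=O)C(C)C)CC[C@]2(C)C[C@H]1OC(C)=O
F3 | step 16 | methyl 8β-acetoxy-5β-hydroxy-3β-(2-methylpropanoyloxy)-4α-(phenylselanyl)eudesm-11(13)-en-12-oate | C=C(C(=O)OC)[C@H]1C[C@]2(O)[C@](C)([Se]c3ccccc3)[C@@H](OC(=O)C(C)C)CC[C@]2(C)C[C@H]1OC(C)=O
F4 | step 16 | methyl 8β-acetoxy-5β-hydroxy-3β-(2-methylpropanoyloxy)eudesma-4(15),11(13)-dien-12-oate | C=C(C(=O)OC)[C@H]1C[C@]2(O)C(=C)[C@@H](OC(=O)C(C)C)CC[C@]2(C)C[C@H]1OC(C)=O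
F5 | step 6 | 3-hydroxy analogue of 10 (C3 epimer mixture) | CC1(SCCCS1)[C@H]2C[C@@H]3C(OC)(OC)C(O)CC[C@]3(C)C=C2OC
F6 | step 6 | 3-hydroxy-10β-methyl-7β-(2-methyl-1,3-dithian-2-yl)-5βH-decalin-4,8-dione (C3 epimer mixture) | CC1(SCCCS1)[C@H]2C[C@@H]3C(=O)C(O)CC[C@]3(C)CC2=O
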